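**Retrosynthetic overview** (isochromene locants: C1 = OCH2, O2, C3, C4, C4a, C5 = CCl, C6/C8 = C=O, C7 = C(Me)OAc, C8a = ring-fusion CH; ring A = carbocycle, ring B = pyran)
1. Ring B is opened last at O2–C3 (6-endo-dig addition of the C1 hydroxyl to a C4a-alkynyl enone); C1 comes off C8a as formaldehyde (aldol) and C4a–C4 is cut to a C4a enol triflate plus an (R)-dienyne (Sonogashira).
2. The strategy rests on the C6(=O)–C7(Me)(O)–C8(=O) triad of ring A: it is the α-ketol isomer of a cyclopentenone carrying hydroxyl and acetyl on one carbon (future C8), so ring A is made by a 1,2-shift of acyl carbon C6 from C8 to the acetyl carbon C7 (ring expansion from five to six, C7 set stereospecifically).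
3. The acetyl-hydroxy-cyclopentenone comes from cyclopentane-1,3-dione by C2 chlorination, O-methylation, kinetic α′-acetylation and catalytic asymmetric α-hydroxylation.
4. The dienyne comes from (R)-2-methylbutanoic acid by two E-selective Wittig homologations and a one-carbon alkynylation.
5. Ring order: five-membered carbocycle, then ring A (expansion), then ring B (pyran closure).

Key step: step 5

Remark: C8a–H is α to the C8 ketone and vinylogous to the C6 ketone, so C8a is treated as an equilibrating centre that is fixed only in the last step; compounds that can enolise towards C8a or C5 are drawn as keto tautomers.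

**Step 1**
Reactants: 1 cyclopentane-1,3-dione
Product: 2 2-chlorocyclopentane-1,3-dione
Conditions: N-chlorosuccinimide (1.0 equiv), MeCN, 0 °C to rt
Reagents that add atoms: N-chlorosuccinimide, ClN1C(=O)CCC1=O
Why: Electrophilic α-chlorination of the enol of a cyclic 1,3-dione, in which C2 is the only nucleophilic carbon and one equivalent of reagent at low temperature limits dichlorination.

**Step 2**
Reactants: 2 2-chlorocyclopentane-1,3-dione
Product: 3 2-chloro-3-methoxycyclopent-2-en-1-one
Conditions: MeOH, HC(OMe)3 (2 equiv), TsOH·H2O (cat.), 50 °C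
Reagents that add atoms: methanol, CO
Why: Acid-catalysed enol etherification of a symmetric 1,3-dione (vinylogous Fischer esterification) with orthoformate as water scavenger, so that only one constitution can form.

**Step 3**
Reactants: 3 2-chloro-3-methoxycyclopent-2-en-1-one
Product: 5 5-acetyl-2-chloro-3-methoxycyclopent-2-en-1-one, via lithium 5-chloro-4-methoxycyclopenta-1,4-dien-1-olate 4 (not isolated)
Conditions: LiN(iPr)2 (2.1 equiv), THF, −78 °C; then 1-acetylbenzotriazole (1.1 equiv), −78 °C to 0 °C; aq. NH4Cl
Reagents that add atoms: 1-acetyl-1H-benzotriazole, CC(=O)n1nnc2ccccc12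
Why: Kinetic α′-deprotonation of the vinylogous ester at C5 by the hindered amide, then Claisen-type C-acylation of the enolate with an N-acylbenzotriazole, the second equivalent of base taking up the acidic β-diketone as it forms.

**Step 4**
Reactants: 5 5-acetyl-2-chloro-3-methoxycyclopent-2-en-1-one
Product: 6 (5S)-5-acetyl-2-chloro-5-hydroxy-3-methoxycyclopent-2-en-1-one
Conditions: cumene hydroperoxide (1.3 equiv), N-(anthracen-9-ylmethyl)cinchonidinium or -cinchoninium chloride (10 mol%), toluene / 50% aq. K2HPO4, 0 °C
Reagents that add atoms: cumene hydroperoxide, CC(C)(OO)c1ccccc1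
Why: Phase-transfer-catalysed asymmetric α-hydroxylation of an α-substituted cyclic β-dicarbonyl compound, in which the chiral ammonium enolate ion pair attacks the terminal peroxide oxygen on one face and so sets the carbinol centre; the (S) ketol is taken from whichever pseudo-enantiomeric cinchonidinium or cinchoninium salt delivers it, and the weak base and low temperature hold back retro-Claisen loss of the acetyl group.

**Step 5**
Reactants: 6 (5S)-5-acetyl-2-chloro-5-hydroxy-3-methoxycyclopent-2-en-1-one
Product: 8 (2R)-4-chloro-2-hydroxy-5-methoxy-2-methylcyclohex-4-ene-1,3-dione, via di-tert-butoxyaluminium alkoxide chelate 7 (not isolated)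
Conditions: Al(OtBu)3 (1.5 equiv), toluene, 60 °C; aq. KNaC4H4O6 work-up
Reagents that add atoms: none
Why: Proposed new method: alkoxide exchange gives the aluminium alkoxide 7, whose metal also binds the acetyl oxygen, so the carbinol C–O and the acetyl C=O are syn-periplanar and the two ring bonds of the carbinol carbon stand above and below the chelate; as the carbinol carbon (future C8) becomes a ketone, ring acyl carbon C6 shifts suprafacially to the acetyl carbon (future C7), forming C6–C7 and breaking C6–C8. The closest known reaction types are the aluminium-alkoxide α-ketol ring expansion of 1-acyl-1-hydroxycyclopentanes to 2-hydroxy-2-alkylcyclohexanones and the acyl-migrating tertiary ketol shifts of α-hydroxy-β-dicarbonyl compounds (acetolactate type, and the acyloin ring contraction of hop α-acids, which is this shift in the opposite sense); new here is a vinylogous-ester acyl carbon migrating in the ring-enlarging direction. Ring A is not closed by a cyclisation but grows from five to six members by the 1,2-shift, so no exo or endo mode applies. The one new stereocentre, C7, is set by the stereospecific shift: through the chelated syn-periplanar geometry the (S) carbinol of 6 is relayed to (R)-C7, whereas the non-chelated anti-periplanar rotamer would give the antipode, which is why a strongly chelating, non-reducing and poorly nucleophilic tert-butoxide is used. The selectivity needed is migration of acyl C6 instead of the ring CH2 (which would give a 1,2-dione) and instead of acetyl C-to-O transfer; it should be secured by the higher migratory aptitude of acyl groups in ketol shifts, by relief of cyclopentenone strain, and by the product being drained as the aluminium dienolate of the much more acidic six-membered system (C8a–H2).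

**Step 6**
Reactants: 8 (2R)-4-chloro-2-hydroxy-5-methoxy-2-methylcyclohex-4-ene-1,3-dione
Product: 9 (1R)-3-chloro-4-methoxy-1-methyl-2,6-dioxocyclohex-3-en-1-yl acetate
Conditions: Ac2O (3 equiv), Sc(OTf)3 (5 mol%), MeCN, −20 °C to 0 °C; aq. NaHCO3
Reagents that add atoms: acetic anhydride, CC(=O)OC(C)=O
Why: Lewis-acid-catalysed acylation of a hindered tertiary alcohol with an anhydride, preferred to amine-promoted acylation so that the acidic C8a methylene is not enolised; an enol ester that might form at the C8 oxygen is a vinylogous anhydride and should not survive the bicarbonate work-up.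

**Step 7**
Reactants: 9 (1R)-3-chloro-4-methoxy-1-methyl-2,6-dioxocyclohex-3-en-1-yl acetate
Product: 10 (1R)-3-chloro-4-hydroxy-1-methyl-2,6-dioxocyclohex-3-en-1-yl acetate
Conditions: 2 M aq. HCl, THF, rt
Reagents that add atoms: water, O
Why: Acid hydrolysis of a vinylogous methyl ester by addition of water at C4a and loss of methanol; the tertiary acetate tolerates cold dilute acid, and C7 stays stereogenic in the trione because the C5 chlorine keeps its two flanks different.

**Step 8**
Reactants: 10 (1R)-3-chloro-4-hydroxy-1-methyl-2,6-dioxocyclohex-3-en-1-yl acetate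
Product: 11 (1R)-3-chloro-1-methyl-2,6-dioxo-4-[(trifluoromethanesulfonyl)oxy]cyclohex-3-en-1-yl acetate
Conditions: 2,6-lutidine (1.3 equiv), CH2Cl2, −78 °C; then Tf2O (1.05 equiv), −78 °C
Reagents that add atoms: trifluoromethanesulfonic anhydride, O=S(=O)(OS(=O)(=O)C(F)(F)F)C(F)(F)F
Why: Enol triflate formation from the enolate of a cyclic 1,3-dione, in which the C4a oxygen is the only enolate oxygen not flanked by the quaternary C7 and should therefore be sulfonylated, as enol derivatisation of 4,4-disubstituted cyclohexane-1,3-diones occurs at the carbonyl remote from the quaternary carbon.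

**Step 9**
Reactants: 12 (R)-2-methylbutanoic acid
Product: 13 (R)-2-methylbutan-1-ol
Conditions: LiAlH4 (1.2 equiv), Et2O, 0 °C to reflux; aqueous work-up
Reagents that add atoms: none
Why: Hydride reduction of a carboxylic acid to the primary alcohol, which does not touch the α-stereocentre.

**Step 10**
Reactants: 13 (R)-2-methylbutan-1-ol
Product: 15 ethyl (2E,4R)-2,4-dimethylhex-2-enoate, via (R)-2-methylbutanal 14 (not isolated)
Conditions: PhI(OAc)2 (1.1 equiv), TEMPO (10 mol%), CH2Cl2, rt; then Ph3P=C(CH3)CO2Et (1.5 equiv), rt to 40 °C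
Reagents that add atoms: ethyl 2-(triphenylphosphoranylidene)propanoate, CCOC(=O)C(C)=P(c1ccccc1)(c1ccccc1)c1ccccc1
Why: Nitroxyl-catalysed oxidation under base-free conditions should give the α-chiral aldehyde without epimerisation, and the stabilised ylide added to the same flask converts it by an E-selective Wittig reaction into the trisubstituted enoate.

**Step 11**
Reactants: 15 ethyl (2E,4R)-2,4-dimethylhex-2-enoate
Product: 16 (2E,4R)-2,4-dimethylhex-2-en-1-ol
Conditions: iBu2AlH (2.2 equiv), CH2Cl2, −78 °C to 0 °C; aq. KNaC4H4O6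
Reagents that add atoms: none
Why: 1,2-Reduction of an α,β-unsaturated ester to the allylic alcohol by an aluminium hydride, leaving the double-bond geometry untouched.

**Step 12**
Reactants: 16 (2E,4R)-2,4-dimethylhex-2-en-1-ol
Product: 17 (2E,4R)-2,4-dimethylhex-2-enal
Conditions: MnO2 (10 equiv), CH2Cl2, rt
Reagents that add atoms: none
Why: Selective heterogeneous allylic oxidation by MnO2, which neither isomerises the alkene nor over-oxidises the enal.

**Step 13**
Reactants: 17 (2E,4R)-2,4-dimethylhex-2-enal
Product: 18 (2E,4E,6R)-4,6-dimethylocta-2,4-dienal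
Conditions: Ph3P=CHCHO (1.2 equiv), toluene, 80 °C
Reagents that add atoms: 2-(triphenylphosphoranylidene)acetaldehyde, O=CC=P(c1ccccc1)(c1ccccc1)c1ccccc1
Why: Wittig reaction with a formyl-stabilised ylide, which should form the new disubstituted double bond with E geometry and stop at the dienal because the product is the poorer electrophile.

**Step 14**
Reactants: 18 (2E,4E,6R)-4,6-dimethylocta-2,4-dienal
Product: 19 (3E,5E,7R)-5,7-dimethylnona-3,5-dien-1-yne
Conditions: Me3SiCHN2 (1.2 equiv), n-BuLi (1.2 equiv), THF, −78 °C; then 18, −78 °C to rt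
Reagents that add atoms: trimethylsilyldiazomethane, C[Si](C)(C)C=[N+]=[N-]
Why: Colvin rearrangement, in which the lithiated silyldiazomethane adds to the aldehyde, Peterson-type elimination gives the diazoalkene, and loss of N2 with 1,2-hydride shift of the alkylidene carbene gives the terminal alkyne without disturbing the diene or the remote stereocentre.

**Step 15**
Reactants: 11 (1R)-3-chloro-1-methyl-2,6-dioxo-4-[(trifluoromethanesulfonyl)oxy]cyclohex-3-en-1-yl acetate; 19 (3E,5E,7R)-5,7-dimethylnona-3,5-dien-1-yne
Product: 20 (1R)-3-chloro-4-[(3E,5E,7R)-5,7-dimethylnona-3,5-dien-1-yn-1-yl]-1-methyl-2,6-dioxocyclohex-3-en-1-yl acetate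
Conditions: Pd(PPh3)2Cl2 (5 mol%), CuI (10 mol%), iPr2NEt (2 equiv), THF, 0 °C to rt
Reagents that add atoms: none
Why: Sonogashira coupling of an electron-poor enol triflate, where oxidative addition at C4a–OTf is far faster than at the C5–Cl bond and a tertiary amine is used so that no amine can add to the β-position of the enone.

**Step 16**
Reactants: 20 (1R)-3-chloro-4-[(3E,5E,7R)-5,7-dimethylnona-3,5-dien-1-yn-1-yl]-1-methyl-2,6-dioxocyclohex-3-en-1-yl acetate
Product: 21 (1R)-3-chloro-4-[(3E,5E,7R)-5,7-dimethylnona-3,5-dien-1-yn-1-yl]-1-methyl-2-oxo-6-[(trimethylsilyl)oxy]cyclohexa-3,5-dien-1-yl acetate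
Conditions: Me3SiOTf (1.2 equiv), Et3N (1.5 equiv), CH2Cl2, −20 °C to 0 °C; non-aqueous work-up, used crude
Reagents that add atoms: trimethylsilyl trifluoromethanesulfonate, C[Si](C)(C)OS(=O)(=O)C(F)(F)F
Why: Soft enolisation of the only enolisable position (the C8a methylene next to the C8 ketone) with a silyl triflate and a tertiary amine gives the silyl dienol ether, and the O6-silylated isomer, should it form, is a derivative of the same dienolate and reacts alike in step 17.

**Step 17**
Reactants: 21 (1R)-3-chloro-4-[(3E,5E,7R)-5,7-dimethylnona-3,5-dien-1-yn-1-yl]-1-methyl-2-oxo-6-[(trimethylsilyl)oxy]cyclohexa-3,5-dien-1-yl acetate; 22 formaldehyde (aqueous solution made from paraformaldehyde)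
Product: 23 (1R,5RS)-3-chloro-4-[(3E,5E,7R)-5,7-dimethylnona-3,5-dien-1-yn-1-yl]-5-(hydroxymethyl)-1-methyl-2,6-dioxocyclohex-3-en-1-yl acetate
Conditions: aq. HCHO (5 equiv), Sc(OTf)3 (10 mol%), THF–H2O (9:1), −20 °C to 0 °C; used directly
Reagents that add atoms: none
Why: Mukaiyama aldol reaction with formaldehyde under water-tolerant Lewis acid catalysis, in which the silyl dienol ether reacts once at the unsubstituted C8a terminus (the chlorine-bearing C5 terminus would have to become quaternary) and so avoids the double hydroxymethylation and dehydration of base-mediated formaldehyde aldols; the new C8a centre forms without reliable control and is carried as an epimer mixture because step 18 corrects it.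

**Step 18**
Reactants: 23 (1R,5RS)-3-chloro-4-[(3E,5E,7R)-5,7-dimethylnona-3,5-dien-1-yn-1-yl]-5-(hydroxymethyl)-1-methyl-2,6-dioxocyclohex-3-en-1-yl acetate
Product: 25 (7R,8aR)-5-chloro-3-[(1E,3E,5R)-3,5-dimethylhepta-1,3-dien-1-yl]-7-methyl-6,8-dioxo-6,7,8,8a-tetrahydro-1H-isochromen-7-yl acetate, via C8a-epimeric isochromene mixture 24 (not isolated)
Conditions: Ph3PAuNTf2 (5 mol%), CH2Cl2, 0 °C to rt; then Et3N (0.2 equiv), rt
Reagents that add atoms: none
Why: Gold-catalysed 6-endo-dig hydroalkoxylation, in which the C1 hydroxyl attacks the gold-activated alkyne at C3 (the δ-position of the ynenone and the carbon bearing the dienyl donor) and protodeauration at C4 closes ring B; the trace of tertiary amine then equilibrates the acidic C8a–H so that C8a is set under thermodynamic control, the (8aR) epimer being expected to prevail because, with C8a–H held pseudoaxial by the fused pyran, only it lets the C7 acetoxy group stand axial (perpendicular to both flanking carbonyl dipoles) with the C7 methyl equatorial.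

**Compound list**
1 | cyclopentane-1,3-dione | O=C1CCC(=O)C1 | starting material
2 | 2-chlorocyclopentane-1,3-dione | O=C1CCC(=O)C1Cl | intermediate
3 | 2-chloro-3-methoxycyclopent-2-en-1-one | COC1=C(Cl)C(=O)CC1 | intermediate
4 | lithium 5-chloro-4-methoxycyclopenta-1,4-dien-1-olate | [Li+].COC1=C(Cl)C([O-])=CC1 | intermediate (not isolated)
5 | 5-acetyl-2-chloro-3-methoxycyclopent-2-en-1-one | COC1=C(Cl)C(=O)C(C(C)=O)C1 | intermediate
6 | (5S)-5-acetyl-2-chloro-5-hydroxy-3-methoxycyclopent-2-en-1-one | COC1=C(Cl)C(=O)[C@@](O)(C(C)=O)C1 | intermediate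
7 | di-tert-butoxyaluminium alkoxide chelate of 6 | COC1=C(Cl)C(=O)[C@@](O[Al](OC(C)(C)C)OC(C)(C)C)(C(C)=O)C1 | intermediate (not isolated)
8 | (2R)-4-chloro-2-hydroxy-5-methoxy-2-methylcyclohex-4-ene-1,3-dione | COC1=C(Cl)C(=O)[C@](C)(O)C(=O)C1 | intermediate
9 | (1R)-3-chloro-4-methoxy-1-methyl-2,6-dioxocyclohex-3-en-1-yl acetate | COC1=C(Cl)C(=O)[C@](C)(OC(C)=O)C(=O)C1 | intermediate
10 | (1R)-3-chloro-4-hydroxy-1-methyl-2,6-dioxocyclohex-3-en-1-yl acetate | OC1=C(Cl)C(=O)[C@](C)(OC(C)=O)C(=O)C1 | intermediate
11 | (1R)-3-chloro-1-methyl-2,6-dioxo-4-[(trifluoromethanesulfonyl)oxy]cyclohex-3-en-1-yl acetate | O=S(=O)(OC1=C(Cl)C(=O)[C@](C)(OC(C)=O)C(=O)C1)C(F)(F)F | intermediate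
12 | (R)-2-methylbutanoic acid | CC[C@@H](C)C(O)=O | starting material
13 | (R)-2-methylbutan-1-ol | CC[C@@H](C)CO | intermediate
14 | (R)-2-methylbutanal | CC[C@@H](C)C=O | intermediate (not isolated)
15 | ethyl (2E,4R)-2,4-dimethylhex-2-enoate | CC[C@@H](C)/C=C(C)/C(=O)OCC | intermediate
16 | (2E,4R)-2,4-dimethylhex-2-en-1-ol | CC[C@@H](C)/C=C(C)/CO | intermediate
17 | (2E,4R)-2,4-dimethylhex-2-enal | CC[C@@H](C)/C=C(C)/C=O | intermediate
18 | (2E,4E,6R)-4,6-dimethylocta-2,4-dienal | CC[C@@H](C)/C=C(C)/C=C/C=O | intermediate
19 | (3E,5E,7R)-5,7-dimethylnona-3,5-dien-1-yne | CC[C@@H](C)/C=C(C)/C=C/C#C | intermediate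
20 | (1R)-3-chloro-4-[(3E,5E,7R)-5,7-dimethylnona-3,5-dien-1-yn-1-yl]-1-methyl-2,6-dioxocyclohex-3-en-1-yl acetate | CC[C@@H](C)/C=C(C)/C=C/C#CC1=C(Cl)C(=O)[C@](C)(OC(C)=O)C(=O)C1 | intermediate
21 | (1R)-3-chloro-4-[(3E,5E,7R)-5,7-dimethylnona-3,5-dien-1-yn-1-yl]-1-methyl-2-oxo-6-[(trimethylsilyl)oxy]cyclohexa-3,5-dien-1-yl acetate | CC[C@@H](C)/C=C(C)/C=C/C#CC1=C(Cl)C(=O)[C@](C)(OC(C)=O)C(O[Si](C)(C)C)=C1 | intermediate
22 | formaldehyde (from paraformaldehyde) | C=O | starting material
23 | (1R,5RS)-3-chloro-4-[(3E,5E,7R)-5,7-dimethylnona-3,5-dien-1-yn-1-yl]-5-(hydroxymethyl)-1-methyl-2,6-dioxocyclohex-3-en-1-yl acetate (C8a epimer mixture) | CC[C@@H](C)/C=C(C)/C=C/C#CC1=C(Cl)C(=O)[C@](C)(OC(C)=O)C(=O)C1CO | intermediate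
24 | (7R,8aRS)-5-chloro-3-[(1E,3E,5R)-3,5-dimethylhepta-1,3-dien-1-yl]-7-methyl-6,8-dioxo-6,7,8,8a-tetrahydro-1H-isochromen-7-yl acetate (C8a epimer mixture) | CC[C@@H](C)/C=C(C)/C=C/C1=CC2=C(Cl)C(=O)[C@](C)(OC(C)=O)C(=O)C2CO1 | intermediate (not isolated)
25 | (7R,8aR)-5-chloro-3-[(1E,3E,5R)-3,5-dimethylhepta-1,3-dien-1-yl]-7-methyl-6,8-dioxo-6,7,8,8a-tetrahydro-1H-isochromen-7-yl acetate | CC[C@@H](C)/C=C(C)/C=C/C1=CC2=C(Cl)C(=O)[C@](C)(OC(C)=O)C(=O)[C@H]2CO1 | target

**Step count**
Total: 18 steps. Longest linear sequence: 12 steps (steps 1–8 and 15–18, from cyclopentane-1,3-dione); the dienyne branch is 6 steps (steps 9–14).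

**Steps most likely to fail**

Step 5 (key step). The ring CH2 may migrate instead of the acyl carbon, the acetyl group may transfer from carbon to oxygen, the shift may run through a non-chelated rotamer or reverse and so erode the configuration at C7, or the equilibrium may not favour the six-membered ring. The fallback uses known dearomatisation chemistry. No numbered cyclopentanoid can be reused, so it sets out from the new commercial material 2-methylbenzene-1,3,5-triol F1 in place of compound 1 and comes back to the route at compound 9. Acid-catalysed mono-O-methylation (MeOH, HCl) at the unhindered hydroxyl para to the methyl group would give 5-methoxy-2-methylbenzene-1,3-diol F2. Chlorination with N-chlorosuccinimide at one of its two equivalent ring CH positions would give 4-chloro-5-methoxy-2-methylbenzene-1,3-diol F3. Wessely acetoxylation (Pb(OAc)4, AcOH) at the methyl-bearing carbon between the two phenols would give racemic 3-chloro-4-methoxy-1-methyl-2,6-dioxocyclohex-3-en-1-yl acetate F4. Preparative chiral-phase HPLC would then separate the (R) enantiomer, which is compound 9, and the route continues at step 7.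

Step 8. Sulfonylation may occur at the hindered C6 or C8 oxygen instead of the C4a oxygen, or twice. The fallback sets out from compound 9 and comes back at compound 20. It replaces the ambident enolate by an addition–elimination that can only take place at the methoxy-bearing C4a: thiophenol with catalytic TsOH would give (1R)-3-chloro-1-methyl-2,6-dioxo-4-(phenylsulfanyl)cyclohex-3-en-1-yl acetate F5. Dienyne 19 would be stannylated with Bu3SnOMe to tributyl[(3E,5E,7R)-5,7-dimethylnona-3,5-dien-1-yn-1-yl]stannane F6. A Liebeskind–Srogl coupling of F5 with F6 (Pd2(dba)3, tri(2-furyl)phosphine, copper thiophene-2-carboxylate CuO2CC4H3S, THF) would give compound 20, and the route continues at step 16.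

Step 18. The thermodynamic bias between the C8a epimers may be too small, the amine may open ring B by retro-oxa-Michael elimination during equilibration, or the hydroxyl may add 5-exo instead of 6-endo. The fallback sets out from compound 21 and comes back at compound 25. It sets C8a kinetically under reagent control and uses no base afterwards. A catalytic asymmetric Mukaiyama hydroxymethylation of 21 with aqueous formaldehyde 22 would be run with Sc(OTf)3 and the matched antipode of 6,6'-bis(1-hydroxy-2,2-dimethylpropyl)-2,2'-bipyridine. It would give the single epimer (1R,5R)-3-chloro-4-[(3E,5E,7R)-5,7-dimethylnona-3,5-dien-1-yn-1-yl]-5-(hydroxymethyl)-1-methyl-2,6-dioxocyclohex-3-en-1-yl acetate F7. F7 would be cyclised with Ph3PAuNTf2 alone and worked up under neutral conditions to give compound 25 directly.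

**Further compounds**
F1 | step 5 | 2-methylbenzene-1,3,5-triol | Cc1c(O)cc(O)cc1O
F2 | step 5 | 5-methoxy-2-methylbenzene-1,3-diol | COc1cc(O)c(C)c(O)c1
F3 | step 5 | 4-chloro-5-methoxy-2-methylbenzene-1,3-diol | COc1cc(O)c(C)c(O)c1Cl
F4 | step 5 | racemic 3-chloro-4-methoxy-1-methyl-2,6-dioxocyclohex-3-en-1-yl acetate | COC1=C(Cl)C(=O)C(C)(OC(C)=O)C(=O)C1
F5 | step 8 | (1R)-3-chloro-1-methyl-2,6-dioxo-4-(phenylsulfanyl)cyclohex-3-en-1-yl acetate | c1ccc(cc1)SC2=C(Cl)C(=O)[C@](C)(OC(C)=O)C(=O)C2
F6 | step 8 | tributyl[(3E,5E,7R)-5,7-dimethylnona-3,5-dien-1-yn-1-yl]stannane | CC[C@@H](C)/C=C(C)/C=C/C#C[Sn](CCCC)(CCCC)CCCC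
F7 | step 18 | (1R,5R)-3-chloro-4-[(3E,5E,7R)-5,7-dimethylnona-3,5-dien-1-yn-1-yl]-5-(hydroxymethyl)-1-methyl-2,6-dioxocyclohex-3-en-1-yl acetate | CC[C@@H](C)/C=C(C)/C=C/C#CC1=C(Cl)C(=O)[C@](C)(OC(C)=O)C(=O)[C@H]1CO
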